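## Retrosynthetic overview

- The target is disconnected at the bond between carbonyl carbon C1 and chain-bearing C6 (Moore rearrangement), which leads back to racemic 4-(henicos-1-ynyl)-4-hydroxy-2-methoxycyclobut-2-enone. The quinone ring is the only ring formed in the route and it is formed last.
- That cyclobutenone comes from the silylated adduct of henicos-1-ynyllithium and dimethyl squarate by hydride 1,2-addition, acid-induced 1,3-carbonyl transposition (the ring methoxy next to the carbinol carbon is exchanged for hydrogen) and desilylation. The four-membered ring is bought, serves as a temporary ring and is consumed in the key step.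
- Henicos-1-yne comes from 1-bromononadecane and lithium acetylide.
- Enabling feature (quinone numbering: C1 is the carbonyl between methoxy-bearing C2 and nonadecyl-bearing C6, C4 is the other carbonyl): C4(=O)–C5(H)=C6(alkyl) is a masked propargylic carbinol HO–C4–C5≡C6–alkyl whose O–H hydrogen ends on C5, and C1–C2(OMe)=C3(H)–C4 is a masked cyclobutenone whose C1–C4 bond opens to a ketene at C1. The para-dioxygenated ring with a free C5–H is therefore an isomer of a squarate–alkyne adduct.

Key step: step 5

Remark: the target has no stereocentre. Every intermediate carrying the quaternary carbinol carbon is handled as a racemate (8 as a mixture of diastereomers). 1-Bromononadecane, lithium acetylide–ethylenediamine complex and dimethyl squarate are taken as purchased.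

## Route

Step 1
Reactants: 1 1-bromononadecane; 2 lithium acetylide–ethylenediamine complex
Product: 3 henicos-1-yne
Conditions: LiC≡CH·H2NCH2CH2NH2 (1.5 equiv), DMSO/THF, 5 °C → rt
Reagents that add atoms: none
Why: SN2 alkylation of an acetylide anion by an unhindered primary bromide in a dipolar aprotic medium should give the terminal alkyne directly, with little competing elimination.

Step 2
Reactants: 3 henicos-1-yne; 4 dimethyl squarate (3,4-dimethoxycyclobut-3-ene-1,2-dione)
Product: 7 4-(henicos-1-yn-1-yl)-2,3-dimethoxy-4-[(triethylsilyl)oxy]cyclobut-2-en-1-one (racemic), via henicos-1-yn-1-yllithium 5 (not isolated), via lithium cyclobutenolate 6 (not isolated)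
Conditions: n-BuLi (0.95 equiv based on 3), THF, −78 → 0 °C; cannulated into 4, THF, −78 °C; then Et3SiOTf, −78 → −20 °C
Reagents that add atoms: triethylsilyl trifluoromethanesulfonate, CC[Si](CC)(CC)OS(=O)(=O)C(F)(F)F
Why: Alkynyllithium 1,2-addition to one of the two equivalent carbonyls of a squarate ester should stop at mono-addition because the alkoxide-substituted vinylogous ester left behind is far less electrophilic, and the hindered tertiary lithium alkoxide is then O-silylated by the silyl triflate; the new quaternary carbinol centre forms as a racemate and is erased in step 5.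

Step 3
Reactants: 7 4-(henicos-1-yn-1-yl)-2,3-dimethoxy-4-[(triethylsilyl)oxy]cyclobut-2-en-1-one
Product: 9 4-(henicos-1-yn-1-yl)-2-methoxy-4-[(triethylsilyl)oxy]cyclobut-2-en-1-one (racemic), via allylic alcohol 8 (not isolated)
Conditions: i-Bu2AlH (1.2 equiv), toluene, −78 °C; then 1 M aq. HCl, THF, 0 °C, short contact time
Reagents that add atoms: water, O
Why: Hydride 1,2-addition to the vinylogous ester carbonyl, then acid-induced ionisation of the secondary allylic hydroxyl to a methoxy-stabilised cyclobutenyl cation, capture by water at the methoxy-bearing terminus and loss of methanol amount to a Stork–Danheiser-type 1,3-carbonyl transposition that puts hydrogen next to the carbinol carbon, while the silylated tertiary oxygen cannot compete as a leaving group; the secondary carbinol centre of 8 is erased in the same operation.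

Step 4
Reactants: 9 4-(henicos-1-yn-1-yl)-2-methoxy-4-[(triethylsilyl)oxy]cyclobut-2-en-1-one
Product: 10 4-(henicos-1-yn-1-yl)-4-hydroxy-2-methoxycyclobut-2-en-1-one (racemic)
Conditions: HF·pyridine, THF/pyridine, 0 °C → rt
Reagents that add atoms: none
Why: Fluoride-driven cleavage of the Si–O bond under buffered, weakly acidic conditions should free the tertiary alcohol without the base-induced ring opening or the acid-induced ionisation to which 4-hydroxycyclobutenones are prone.

Step 5
Reactants: 10 4-(henicos-1-yn-1-yl)-4-hydroxy-2-methoxycyclobut-2-en-1-one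
Product: 13 2-methoxy-6-nonadecyl-1,4-benzoquinone (target), via enynylketene 11 (not isolated), via aryl diradical 12 (not isolated)
Conditions: degassed p-xylene (0.01 M), reflux (138 °C), argon
Reagents that add atoms: none
Why: Moore rearrangement: heating opens the C1–C4 bond of the cyclobutenone in a conrotatory 4π-electrocyclic ring opening in which the hydroxyl rotates outward, so that the alkynyl group lies cis to the new ketene in (3E)-enynylketene 11. The ketene carbon (future C1) then bonds to the distal alkyne carbon (future C6, carrying the nonadecyl chain) in a 6-endo-dig closure of the quinone ring, a cycloaromatisation that gives diradical 12 with a σ-radical at C5 and a phenoxyl radical at the C1 oxygen. Transfer of the hydroxyl hydrogen from the C4 oxygen to C5 ends the sequence at the quinone oxidation level, so the ring, both carbonyls and the full substitution pattern arise from an isomerisation that needs no reagent. The closest known reaction type is the thermal ring expansion of squarate-derived 4-alkynyl-4-hydroxycyclobutenones to 1,4-benzoquinones; no stereocentre is formed and the racemic centre of 10 becomes the planar C4. The step needs six-membered closure in preference to 5-exo-dig closure to an alkylidenecyclopentenedione, which the plain primary alkyl group at the alkyne terminus (no radical-stabilising substituent) should secure. The regiochemistry (methoxy at C2, hydrogen at C3 and C5, chain at C6) is fixed by the substitution of 10 and cannot scramble.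

## Compound list

1 | 1-bromononadecane | CCCCCCCCCCCCCCCCCCCBr | starting material
2 | lithium acetylide–ethylenediamine complex | [Li]C#C.NCCN | starting material
3 | henicos-1-yne | CCCCCCCCCCCCCCCCCCCC#C | intermediate
4 | dimethyl squarate (3,4-dimethoxycyclobut-3-ene-1,2-dione) | COC1=C(OC)C(=O)C1=O | starting material
5 | henicos-1-yn-1-yllithium | [Li]C#CCCCCCCCCCCCCCCCCCCC | intermediate (not isolated)
6 | lithium 1-(henicos-1-yn-1-yl)-2,3-dimethoxy-4-oxocyclobut-2-en-1-olate (racemic) | [Li+].[O-]C1(C#CCCCCCCCCCCCCCCCCCCC)C(OC)=C(OC)C1=O | intermediate (not isolated)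
7 | 4-(henicos-1-yn-1-yl)-2,3-dimethoxy-4-[(triethylsilyl)oxy]cyclobut-2-en-1-one (racemic) | CC[Si](CC)(CC)OC1(C#CCCCCCCCCCCCCCCCCCCC)C(OC)=C(OC)C1=O | intermediate
8 | 4-(henicos-1-yn-1-yl)-2,3-dimethoxy-4-[(triethylsilyl)oxy]cyclobut-2-en-1-ol (racemic, mixture of diastereomers) | CC[Si](CC)(CC)OC1(C#CCCCCCCCCCCCCCCCCCCC)C(OC)=C(OC)C1O | intermediate (not isolated)
9 | 4-(henicos-1-yn-1-yl)-2-methoxy-4-[(triethylsilyl)oxy]cyclobut-2-en-1-one (racemic) | CC[Si](CC)(CC)OC1(C#CCCCCCCCCCCCCCCCCCCC)C=C(OC)C1=O | intermediate
10 | 4-(henicos-1-yn-1-yl)-4-hydroxy-2-methoxycyclobut-2-en-1-one (racemic) | OC1(C#CCCCCCCCCCCCCCCCCCCC)C=C(OC)C1=O | intermediate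
11 | (3E)-4-hydroxy-2-methoxypentacosa-1,3-dien-5-yn-1-one (enynylketene) | O=C=C(OC)/C=C(/O)C#CCCCCCCCCCCCCCCCCCCC | intermediate (not isolated)
12 | 4-hydroxy-2-methoxy-6-nonadecylphenoxyl carrying a second unpaired electron at C5 (aryl σ,π-diradical) | CCCCCCCCCCCCCCCCCCCC1=[C]C(O)=CC(OC)=C1[O] | intermediate (not isolated)
13 | 2-methoxy-6-nonadecyl-1,4-benzoquinone (2-methoxy-6-nonadecylcyclohexa-2,5-diene-1,4-dione) | CCCCCCCCCCCCCCCCCCCC1=CC(=O)C=C(OC)C1=O | target

## Step count and risks

Total step count: 5. Longest linear sequence: 5 steps (1 → 3 → 7 → 9 → 10 → 13).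

Steps most likely to fail:

**Step 5 (key step).** The ketene may close in the five-membered exo mode or be trapped by the hydroxyl oxygen, or ring opening of a cyclobutenone with only one donor substituent on the double bond may lag behind decomposition at the temperature needed. The fallback gives up the ring construction and oxidises a ready-made arene; it sets out from 1 and comes back to the route at 13. Guaiacol would be protected (MeOCH2Cl, i-Pr2NEt, CH2Cl2) as 1-methoxy-2-(methoxymethoxy)benzene F1 and lithiated ortho to the acetal oxygen (n-BuLi, THF, 0 °C) to [3-methoxy-2-(methoxymethoxy)phenyl]lithium F2. Alkylation with bromide 1 should give 1-methoxy-2-(methoxymethoxy)-3-nonadecylbenzene F3, and HCl in MeOH should free 2-methoxy-6-nonadecylphenol F4. Teuber oxidation at the free para position with Fremy's salt (KSO3)2NO under phase-transfer conditions should then give 13.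

**Step 3.** Premature loss of the triethylsilyl group, followed by ionisation at the tertiary propargylic carbon, would send the transposition the wrong way; incomplete 1,2-reduction is a lesser concern. The fallback avoids both protection and transposition of the alkyne adduct by using the innate regiochemistry of a semisquarate and a 6π-electrocyclisation; it sets out from 3 and 4 and comes back at 13. Reduction of 4 with LiAlH(O-t-Bu)3 (THF, −78 °C) should give 4-hydroxy-2,3-dimethoxycyclobut-2-en-1-one F5, which concentrated HCl in CH2Cl2 should convert into 3-methoxycyclobut-3-ene-1,2-dione F6. Markovnikov hydroiodination of 3 (NaI, Me3SiCl, H2O, MeCN) would give 2-iodohenicos-1-ene F7, and t-BuLi (2 equiv, Et2O, −78 °C) would turn it into henicos-1-en-2-yllithium F8. F8 should add to the carbonyl of F6 that lies next to the methoxy-bearing carbon, giving 4-(henicos-1-en-2-yl)-4-hydroxy-3-methoxycyclobut-2-en-1-one F9. Heating F9 in toluene should expand the ring to 2-methoxy-6-nonadecylbenzene-1,4-diol F10, which Ag2O should oxidise to 13.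

**Step 4.** Desilylation of the hindered tertiary ether may be slow, and the strained hydroxy enone may open or ionise under the fluoride or acid needed to force it. The fallback changes the protecting-group strategy to a silyl group that is shed in the work-up of the transposition; it sets out from 6 and comes back at 10. Alkoxide 6 would be trapped with Me3SiCl to give 4-(henicos-1-yn-1-yl)-2,3-dimethoxy-4-[(trimethylsilyl)oxy]cyclobut-2-en-1-one F11, which i-Bu2AlH should reduce to 4-(henicos-1-yn-1-yl)-2,3-dimethoxy-4-[(trimethylsilyl)oxy]cyclobut-2-en-1-ol F12. Dilute aqueous HCl in THF should first effect the transposition to 4-(henicos-1-yn-1-yl)-2-methoxy-4-[(trimethylsilyl)oxy]cyclobut-2-en-1-one F13 and then, on longer stirring, hydrolyse the labile trimethylsilyl ether to 10. This relies on the secondary allylic alcohol ionising faster than the trimethylsilyl ether is lost.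

Further compounds
F1 | step 5 | 1-methoxy-2-(methoxymethoxy)benzene | COCOc1ccccc1OC
F2 | step 5 | [3-methoxy-2-(methoxymethoxy)phenyl]lithium | [Li]c1cccc(OC)c1OCOC
F3 | step 5 | 1-methoxy-2-(methoxymethoxy)-3-nonadecylbenzene | CCCCCCCCCCCCCCCCCCCc1cccc(OC)c1OCOC
F4 | step 5 | 2-methoxy-6-nonadecylphenol | CCCCCCCCCCCCCCCCCCCc1cccc(OC)c1O
F5 | step 3 | 4-hydroxy-2,3-dimethoxycyclobut-2-en-1-one (racemic) | OC1C(OC)=C(OC)C1=O
F6 | step 3 | 3-methoxycyclobut-3-ene-1,2-dione | COC1=CC(=O)C1=O
F7 | step 3 | 2-iodohenicos-1-ene | C=C(I)CCCCCCCCCCCCCCCCCCC
F8 | step 3 | henicos-1-en-2-yllithium | [Li]C(=C)CCCCCCCCCCCCCCCCCCC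
F9 | step 3 | 4-(henicos-1-en-2-yl)-4-hydroxy-3-methoxycyclobut-2-en-1-one (racemic) | OC1(C(=C)CCCCCCCCCCCCCCCCCCC)C(OC)=CC1=O
F10 | step 3 | 2-methoxy-6-nonadecylbenzene-1,4-diol | CCCCCCCCCCCCCCCCCCCc1cc(O)cc(OC)c1O
F11 | step 4 | 4-(henicos-1-yn-1-yl)-2,3-dimethoxy-4-[(trimethylsilyl)oxy]cyclobut-2-en-1-one (racemic) | C[Si](C)(C)OC1(C#CCCCCCCCCCCCCCCCCCCC)C(OC)=C(OC)C1=O
F12 | step 4 | 4-(henicos-1-yn-1-yl)-2,3-dimethoxy-4-[(trimethylsilyl)oxy]cyclobut-2-en-1-ol (racemic, mixture of diastereomers) | C[Si](C)(C)OC1(C#CCCCCCCCCCCCCCCCCCCC)C(OC)=C(OC)C1O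
F13 | step 4 | 4-(henicos-1-yn-1-yl)-2-methoxy-4-[(trimethylsilyl)oxy]cyclobut-2-en-1-one (racemic) | C[Si](C)(C)OC1(C#CCCCCCCCCCCCCCCCCCCC)C=C(OC)C1=O
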